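**Assumption:** compounds 1, 10, 15, 19 and the simple reagents are taken as commercial. The C1 carbinol made in step 3 is carried as an epimer mixture because it becomes the C1 ketone in step 15. Atom labels (C1–C15) follow germacrane numbering of the target.

## Retrosynthetic overview
1. Target ⇐ 15‑O‑silyl ether; the 3(2H)‑furanone comes from a transannular Au‑catalysed 5‑endo‑dig cyclisation of an α′‑hydroxy ynone (C10–OH onto C3).
2. The 10‑membered carbocycle is closed at C3–C4 by an intramolecular Sonogashira coupling (terminal alkyne + Z‑vinyl iodide).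
3. The trans α‑methylene‑γ‑lactone and the C7/C8 stereocentres come from an intermolecular Zn‑Barbier coupling (C7–C8) of a bromomethyl butenolide with a C8 aldehyde; the tiglate is added directly afterwards.
4. Aldehyde (C8–C10, C1–C3) from (S)‑2‑methylglycidol (C10 from the chiral pool). Bromolactone from 2‑butyne‑1,4‑diol via Red‑Al/I2 (Z‑C4=C5) and a catalytic asymmetric carboalkoxyallylation (C6).
5. Ring order: butenolide → α‑methylene‑γ‑lactone → 10‑membered carbocycle → furanone.

## Route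

### Fragment A (aldehyde 9)

**Step 1**
Reactants: 1 (S)‑2‑methylglycidol; 2 vinylmagnesium bromide
Product: 3 (2R)‑2‑methylpent‑4‑ene‑1,2‑diol
Conditions: 2 (3 equiv), CuI (10 mol %), THF, −30 → 0 °C
Reagents that add atoms: vinylmagnesium bromide, C=C[Mg]Br
Why: Cu‑catalysed SN2 epoxide opening at the unhindered CH2 terminus; the quaternary carbinol (future C10) is untouched and only its CIP label changes (S→R).

**Step 2**
Reactants: 3
Product: 4 (2R)‑2‑hydroxy‑2‑methylpent‑4‑enal
Conditions: SO3·pyridine, DMSO, iPr2NEt, CH2Cl2, 0 °C; used crude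
Reagents that add atoms: none
Why: Parikh–Doering oxidation touches only the primary alcohol, and the α‑carbon is quaternary so it cannot epimerise.

**Step 3**
Reactants: 4; 5 ethynylmagnesium bromide
Product: 6 (4R)‑4‑methylhept‑6‑en‑1‑yne‑3,4‑diol (C3 epimers)
Conditions: 5 (3 equiv), THF, −78 → 0 °C
Reagents that add atoms: ethynylmagnesium bromide, C#C[Mg]Br
Why: Grignard 1,2‑addition to the aldehyde; the new carbinol (future C1) need not be controlled because it is later oxidised.

**Step 4**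
Reactants: 6; 7 triethylsilyl triflate
Product: 8 (4R)‑4‑methyl‑3,4‑bis(triethylsilyloxy)hept‑6‑en‑1‑yne
Conditions: TESOTf (2.5 equiv), 2,6‑lutidine, CH2Cl2, −78 → 0 °C
Reagents that add atoms: TESOTf, CC[Si](CC)(CC)OS(=O)(=O)C(F)(F)F
Why: silyl triflate silylation protects both the secondary and the tertiary alcohol, preventing lactol formation and β‑elimination in the aldehyde.

**Step 5**
Reactants: 8
Product: 9 (3R)‑3‑methyl‑3,4‑bis(triethylsilyloxy)hex‑5‑ynal
Conditions: O3, CH2Cl2, −78 °C (Sudan III end point); PPh3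
Reagents that add atoms: ozone, [O-][O+]=O
Why: ozonolysis cleaves the terminal alkene much faster than the terminal alkyne, giving the C8 aldehyde.

### Fragment B (bromolactone 17)

**Step 6**
Reactants: 10 but‑2‑yne‑1,4‑diol; 11 TBDPSCl
Product: 12 4‑(tert‑butyldiphenylsilyloxy)but‑2‑yn‑1‑ol
Conditions: 10 (3 equiv), NaH (1 equiv), THF, 0 °C; then TBDPSCl (1 equiv)
Reagents that add atoms: TBDPSCl, CC(C)(C)[Si](Cl)(c1ccccc1)c1ccccc1
Why: statistical monosilylation of a symmetric diol via its mono‑alkoxide.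

**Step 7**
Reactants: 12
Product: 13 (2Z)‑4‑(tert‑butyldiphenylsilyloxy)‑3‑iodobut‑2‑en‑1‑ol
Conditions: Red‑Al, THF, 0 °C; EtOAc; then I2, −78 → 0 °C
Reagents that add atoms: iodine, II (hydride from Red‑Al)
Why: hydroxyl‑directed trans‑hydroalumination then iodinolysis puts iodine on the carbon distal to the free OH and fixes the Z geometry (future C4=C5, with C15 trans to C6).

**Step 8**
Reactants: 13
Product: 14 (2Z)‑4‑(tert‑butyldiphenylsilyloxy)‑3‑iodobut‑2‑enal
Conditions: activated MnO2, CH2Cl2, rt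
Reagents that add atoms: none
Why: neutral allylic oxidation that preserves the olefin geometry.

**Step 9**
Reactants: 14; 15 ethyl 2‑(bromomethyl)acrylate
Product: 16 (5S)‑5‑[(1Z)‑3‑(TBDPSO)‑2‑iodoprop‑1‑enyl]‑3‑methylideneoxolan‑2‑one
Conditions: CrCl2 (10 mol %), carbazole‑bis(oxazoline) ligand (11 mol %), Mn, TMSCl, iPr2NEt, THF, 0 °C → rt; then 1 M HCl/THF. Ligand antipode chosen to give 5S, with the sense confirmed by Mosher analysis on the first run.
Reagents that add atoms: ethyl 2‑(bromomethyl)acrylate, C=C(CBr)C(=O)OCC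
Why: catalytic asymmetric Nozaki–Hiyama–Kishi‑type 2‑(alkoxycarbonyl)allylation followed by lactonisation sets C6 by ligand control, and without Ni the vinyl iodide is inert to Cr(II).

**Step 10**
Reactants: 16
Product: 17 (5S)‑3‑(bromomethyl)‑5‑[(1Z)‑3‑(TBDPSO)‑2‑iodoprop‑1‑enyl]furan‑2(5H)‑one
Conditions: Br2 (1.05 equiv), CH2Cl2, −20 °C, dark; then Et3N (1.05 equiv), −20 → 0 °C
Reagents that add atoms: bromine, BrBr
Why: bromine addition to the exocyclic methylene (the iodo‑olefin is deactivated by iodine and two allylic oxygens) then E2 dehydrobromination into the ring gives the allylic bromide butenolide; base is kept cold and stoichiometric to protect C6.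

### Union and completion

**Step 11**
Reactants: 17; 9
Product: 18 (4R,5S)‑4‑[(1S,3R)‑1‑hydroxy‑3‑methyl‑3,4‑bis(triethylsilyloxy)hex‑5‑ynyl]‑5‑[(1Z)‑3‑(TBDPSO)‑2‑iodoprop‑1‑enyl]‑3‑methylideneoxolan‑2‑one
Conditions: Zn dust, THF/sat. aq NH4Cl, 0 °C → rt
Reagents that add atoms: none
Why: Zn‑Barbier SE2′ allylation through a chair Zimmerman–Traxler transition state; attack at C7 anti to the C6 alkenyl group gives the trans lactone, and the ring‑locked E‑type allyl geometry gives the 7,8‑anti adduct (7R,8S).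

**Step 12**
Reactants: 18; 19 tiglic acid
Product: 20, the 8‑O‑tiglate of 18
Conditions: 19, 2,4,6‑trichlorobenzoyl chloride, Et3N, toluene, rt; then 18, DMAP
Reagents that add atoms: tiglic acid, C/C=C(\C)C(=O)O
Why: Yamaguchi esterification acylates the only free hydroxyl (C8) without deconjugating the tiglate or inverting C8.

**Step 13**
Reactants: 20
Product: 21 (6R,7R,8S,10R)‑10‑membered enyne, 1,10‑bis‑O‑TES, 15‑O‑TBDPS, 8‑O‑tiglate
Conditions: Pd(PPh3)4 (20 mol %), CuI (40 mol %), Et3N, degassed THF, 1 mM, syringe‑pump addition, rt → 40 °C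
Reagents that add atoms: none
Why: intramolecular Sonogashira coupling forms C3–C4 with retention of the Z geometry; the four‑atom tether C7–C10 comfortably spans the roughly 4.8 Å C1···C6 gap of the cis‑enyne.

**Step 14**
Reactants: 21
Product: 22, the 1,10‑diol (15‑O‑TBDPS, 8‑O‑tiglate)
Conditions: CSA (0.2 equiv), MeOH/CH2Cl2, 0 °C
Reagents that add atoms: none
Why: mild acidic methanolysis removes both TES ethers while the primary TBDPS ether, tiglate and lactone survive.

**Step 15**
Reactants: 22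
Product: 23, the α′‑hydroxy ynone (C1 ketone)
Conditions: activated MnO2, CH2Cl2, rt
Reagents that add atoms: none
Why: MnO2 oxidises only the propargylic secondary alcohol, converging both C1 epimers.

**Step 16**
Reactants: 23
Product: 24 15‑O‑TBDPS‑lychnophorolide B
Conditions: (Ph3P)AuNTf2 (5 mol %), toluene, rt
Reagents that add atoms: none
Why: Au(I)‑catalysed transannular 5‑endo‑dig hydroalkoxylation of the ynone by the C10 tertiary OH gives the 3(2H)‑furanone; no stereocentre is affected.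

**Step 17**
Reactants: 24
Product: 25 lychnophorolide B
Conditions: HF·pyridine, pyridine, THF, 0 °C → rt
Reagents that add atoms: none
Why: buffered fluoride desilylation frees the C15 alcohol under non‑basic conditions tolerated by the methylene lactone, tiglate and furanone.

## Compound list
1 | (S)‑2‑methylglycidol | OC[C@@]1(C)CO1 | starting material
2 | vinylmagnesium bromide | C=C[Mg]Br | starting material
3 | (2R)‑2‑methylpent‑4‑ene‑1,2‑diol | C=CC[C@@](C)(O)CO | intermediate
4 | (2R)‑2‑hydroxy‑2‑methylpent‑4‑enal | C=CC[C@@](C)(O)C=O | intermediate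
5 | ethynylmagnesium bromide | C#C[Mg]Br | starting material
6 | (4R)‑4‑methylhept‑6‑en‑1‑yne‑3,4‑diol (C3 epimers) | C=CC[C@@](C)(O)C(O)C#C | intermediate
7 | triethylsilyl triflate | CC[Si](CC)(CC)OS(=O)(=O)C(F)(F)F | starting material
8 | (4R)‑4‑methyl‑3,4‑bis(triethylsilyloxy)hept‑6‑en‑1‑yne | C=CC[C@@](C)(O[Si](CC)(CC)CC)C(O[Si](CC)(CC)CC)C#C | intermediate
9 | (3R)‑3‑methyl‑3,4‑bis(triethylsilyloxy)hex‑5‑ynal | O=CC[C@@](C)(O[Si](CC)(CC)CC)C(O[Si](CC)(CC)CC)C#C | intermediate
10 | but‑2‑yne‑1,4‑diol | OCC#CCO | starting material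
11 | tert‑butyldiphenylsilyl chloride | CC(C)(C)[Si](Cl)(c1ccccc1)c1ccccc1 | starting material
12 | 4‑(TBDPSO)but‑2‑yn‑1‑ol | OCC#CCO[Si](c1ccccc1)(c1ccccc1)C(C)(C)C | intermediate
13 | (2Z)‑4‑(TBDPSO)‑3‑iodobut‑2‑en‑1‑ol | OC/C=C(\I)CO[Si](c1ccccc1)(c1ccccc1)C(C)(C)C | intermediate
14 | (2Z)‑4‑(TBDPSO)‑3‑iodobut‑2‑enal | O=C/C=C(\I)CO[Si](c1ccccc1)(c1ccccc1)C(C)(C)C | intermediate
15 | ethyl 2‑(bromomethyl)acrylate | C=C(CBr)C(=O)OCC | starting material
16 | (5S)‑5‑[(1Z)‑3‑(TBDPSO)‑2‑iodoprop‑1‑enyl]‑3‑methylideneoxolan‑2‑one | C=C1C[C@@H](/C=C(\I)CO[Si](c2ccccc2)(c3ccccc3)C(C)(C)C)OC1=O | intermediate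
17 | (5S)‑3‑(bromomethyl)‑5‑[(1Z)‑3‑(TBDPSO)‑2‑iodoprop‑1‑enyl]furan‑2(5H)‑one | BrCC1=C[C@@H](/C=C(\I)CO[Si](c2ccccc2)(c3ccccc3)C(C)(C)C)OC1=O | intermediate
18 | Barbier adduct, (4R,5S)‑lactone with (1S,3R) side chain, free C8–OH | C=C1C(=O)O[C@H](/C=C(\I)CO[Si](c2ccccc2)(c3ccccc3)C(C)(C)C)[C@H]1[C@@H](O)C[C@@](C)(O[Si](CC)(CC)CC)C(O[Si](CC)(CC)CC)C#C | intermediate
19 | tiglic acid | C/C=C(\C)C(=O)O | starting material
20 | 8‑O‑tiglate of 18 | C=C1C(=O)O[C@H](/C=C(\I)CO[Si](c2ccccc2)(c3ccccc3)C(C)(C)C)[C@H]1[C@@H](OC(=O)/C(C)=C/C)C[C@@](C)(O[Si](CC)(CC)CC)C(O[Si](CC)(CC)CC)C#C | intermediate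
21 | (6R,7R,8S,10R) macrocyclic enyne, 1,10‑bis‑OTES, 15‑OTBDPS | C=C1C(=O)O[C@@H]2/C=C(/CO[Si](c3ccccc3)(c4ccccc4)C(C)(C)C)C#CC(O[Si](CC)(CC)CC)[C@@](C)(C[C@H](OC(=O)/C(C)=C/C)[C@@H]12)O[Si](CC)(CC)CC | intermediate
22 | macrocyclic 1,10‑diol, 15‑OTBDPS | C=C1C(=O)O[C@@H]2/C=C(/CO[Si](c3ccccc3)(c4ccccc4)C(C)(C)C)C#CC(O)[C@@](C)(C[C@H](OC(=O)/C(C)=C/C)[C@@H]12)O | intermediate
23 | macrocyclic α′‑hydroxy ynone, 15‑OTBDPS | C=C1C(=O)O[C@@H]2/C=C(/CO[Si](c3ccccc3)(c4ccccc4)C(C)(C)C)C#CC(=O)[C@@](C)(C[C@H](OC(=O)/C(C)=C/C)[C@@H]12)O | intermediate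
24 | 15‑O‑TBDPS‑lychnophorolide B | C=C1C(=O)O[C@@H]2/C=C(/CO[Si](c4ccccc4)(c5ccccc5)C(C)(C)C)C3=CC(=O)[C@@](C)(C[C@H](OC(=O)/C(C)=C/C)[C@@H]12)O3 | intermediate
25 | lychnophorolide B | C=C1C(=O)O[C@@H]2/C=C(/CO)C3=CC(=O)[C@@](C)(C[C@H](OC(=O)/C(C)=C/C)[C@@H]12)O3 | target

## Summary
Total steps: 17. Longest linear sequence: 12 (steps 1–5 then 11–17, or steps 6–10 then 11–17).

Three steps most likely to fail:
1. **Step 13, Sonogashira macrocyclisation.** Risks are ring strain, oligomerisation or Glaser coupling, a competing Heck reaction onto the methylene lactone, and one C1 epimer cyclising poorly. Fallback: reverse the order of the two unions. Make C3–C4 by intermolecular Sonogashira on a 3‑(hydroxymethyl)butenolide analogue of 17 with C8 carried as a protected alcohol, build the furanone, then install the allylic bromide (Appel) and close the ring at C7–C8 by intramolecular Zn/CrCl2 Barbier allylation.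
2. **Step 10, Br2/Et3N.** Risks are competing halogenation at the iodo‑olefin and base‑induced racemisation of the doubly allylic C6–H. Fallback: avoid electrophilic bromine and amine base. Build a 4‑hydroxy‑3‑methylene lactone by Morita–Baylis–Hillman reaction of an acrylate with the C6‑oxygenated aldehyde, lactonise, and transpose with PBr3 (SN2′) to the bromomethyl butenolide.
3. **Step 9, asymmetric carboalkoxyallylation.** Risks are the ee and sense of induction on a Z‑β‑iodo enal, and Cr‑mediated side reactions. Fallback: run the racemic Zn‑Barbier with 15, lactonise, and carry rac‑17 into step 11 with enantiopure 9. Each bromolactone enantiomer then gives a single reagent‑controlled diastereomer, and these are separated by chromatography (or the hydroxy ester is resolved with a lipase beforehand).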